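## The problem

(8R,8′R)-Auroxanthin (31) is a C2-symmetric C40 carotenoid: two identical bicyclic end groups are joined at C8 and C8′ by an all-E heptaene (C9 to C9′). In each end group a cyclohexane (ring A, C1–C6) is fused along C5–C6 to a 2,5-dihydrofuran (O1, C5, C6, C7, C8). C6 is therefore the ring-fusion carbon, an alkene carbon and the neighbour of two quaternary carbons, the gem-dimethyl C1 and the oxygenated C5. Each half has three stereocentres: the carbinol C3 (S), the quaternary ether carbon C5 (R) and the doubly allylic ether carbon C8 (R). C5 is the anchor: once fixed, the ring fusion forces its methyl group axial on ring A, and this methyl together with the axial C1 methyl can steer a reagent at C3. C8 lies across the ring oxygen on a flat five-membered ring, feels C5 only weakly, and is the centre hardest to set from within. The C8–O1 bond ionises easily to a pentadienyl-type cation (epimerisation, ring opening), and the polyene is sensitive to acid, light and oxygen; the chain should come last and the late steps should be neutral or basic. The enabling feature is the C6=C7–C8 unit: with C8 at the lactone level it is a butenolide whose β-carbon is C6, and in an open-chain precursor the same carbons can be an ynoate, where C6 is an unhindered, electron-poor sp carbon. A tertiary radical at C1 can close ring A onto it and the C5 hydroxyl can close the second ring on C8, around a C5 centre already in place.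

## Retrosynthesis

**Chain.** The two C11=C12 bonds of 31 are cut, giving two molecules of the C15 phosphonium salt 28 and the symmetrical C10 dialdehyde 29; the diacetate 30 is the direct olefination product. This cut needs only one end-group building block and leaves a purchasable centre piece. A cut at C9=C10 would put a carbonyl next to C8 and make C8–H acidic; a cut at C15=C15′ would need a C20 half. The forward reaction must be an olefination that spares the C8–O1 bond, with the E geometry completed by thermal equilibration.

**C8–C9.** 28 goes back through bromide 27 and alcohol 26 to silyl ether 25, which is cut at C8–C9 into the lactol diacetate 20 and the alkenyltrifluoroborate 24. C8 becomes an oxocarbenium carbon, C6=C7 stays where it is, and the C9–C11 arm arrives with its methyl group and its E geometry already fixed in 24. The forward reaction must attack C8 of a flat cation from the face anti to the C5 methyl. The two faces differ only by the C5 and C1 methyl groups against ring methylenes, so this is the weak point of the plan. It is met by separating the C8 epimers and, if needed, recycling the wrong one through the reversible ionisation of C8–O1.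

**Oxidation levels.** 20 comes from loliolide (18) by reductive acetylation, and 18 from the 3-oxo butenolide 17 by ketone reduction. Keeping C3 as a ketone until this point means no C3 stereocentre has to be carried through the earlier steps. The reduction is controlled by the two syn-axial methyl groups, which leave only the equatorial approach open.

**Key disconnection.** 17 is cut at C1–C6 and at O1–C8 to the open-chain ynoate 14. A cut at C5–C6 or C5–O1 would destroy the one centre that can be bought. The chosen cut turns the most congested bond of ring A into the addition of a tertiary radical to a linear sp carbon, at the β-position of an ynoate where such a radical wants to add. The precursor is an acyclic C13 chain with one stereocentre. The forward reaction must deliver a hydrogen atom only to the isopropenyl group and close 6-exo rather than 7-endo. It must also turn both enoate isomers (15 and 16) into the lactone; a radical-mediated E/Z equilibration drained by lactonisation provides for that.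

**Open chain.** The methallyl ketone of 14 is cut at C2–C3, through carbinol 13, to aldehyde 11 and allylboronate 12. Direct acylation of an allylic Grignard reagent was rejected: such reagents do not discriminate between an amide and a lactone or ynoate carbonyl, whereas an allylboronate reacts with the aldehyde alone. 11 comes from diol 10 by selective oxidation of the primary alcohol. The ynoate of 10 is cut at C7–C8 to the silylated alkyne 7 and chloroformate 8. The ester is introduced before any ketone exists because acetylide formation and a ketone do not go together.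

**Chiral pool.** Alkyne 7 is the bis-silyl ether of diol 6, which comes by one-carbon homologation from lactone 4, and 4 from (R)-citramalic acid (1) through dioxolanone 2. The tertiary carbinol of 1 becomes C5, its own carboxyl becomes C6, and the CH2CO2H arm becomes C4 and C3. No step touches the stereocentre.

**Side arm.** 24 comes from boronate 23, made by syn-borylation of silyl ether 22 of but-2-yn-1-ol (21). The syn addition fixes the later 9E geometry.

## Roads not taken

**Alternative 1:** The cut is O1–C5, with a temporary C6–Se bond. The monocyclic C8 carbinol A1 would be treated with an arylselenenyl chloride; the seleniranium ion on C5=C6 is opened 5-endo by the C8 hydroxyl to give selenide A2, and oxidative syn-elimination toward C7 would install C6=C7.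
- Merits: ring A with C3 comes from a known hydroxycyclohexene building block. C8 is a carbinol that can be set beforehand by reagent control, which is more reliable than anything the chosen plan does at C8. The elimination has only the C7 hydrogens to use.
- Weak points: the quaternary C5 is now formed under substrate control, through a reversible seleniranium ion on a tetrasubstituted alkene whose only bias is the remote C3 silyloxy group. A wrong C5 cannot be repaired, and selenium is used stoichiometrically.
- Comparison: this road is better at C8 and probably shorter to the C15 stage. The chosen plan sets against it that C5 is bought, C3 is set reliably, and its weak centre C8 is the one centre that can be re-equilibrated.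

**Alternative 2:** The cut is C14–C15 and C14′–C15′. Two molecules of the C19 alkenyl iodide A3 would be coupled with acetylene A4 (zerovalent palladium, monovalent copper) to the 15,15′-didehydro compound A5, followed by semihydrogenation and Z-to-E isomerisation.
- Merits: the coupling is mild and nearly neutral, and no carbanion is conjugated to the C8–O1 bond. That is a real advantage over the ylide of 28.
- Weak points: it is a chain tactic only. A3 already contains the complete end group, so C5, C3 and C8 remain unsolved, and A3 must be made from a C15 unit by further olefination and iodoalkene formation. Double coupling to a gas and semihydrogenation beside many alkenes add their own risks.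
- Comparison: as an endgame it is as good or better in mildness, but longer per half. The chosen plan has a purchasable centre piece (29) and a single olefination.

**Alternative 3:** The cut is C1–C6 and O1–C5 in one cationic step. Acid would protonate the isopropenyl group of the allenic carbinol A6; the C1 cation is taken by the central allene carbon C6, and the C8 hydroxyl captures the resulting C5 cation to give ester A7.
- Merits: both rings and two bonds form from an open chain, and C8 is set beforehand. On paper it is the shortest route.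
- Weak points: C5 is created in the step, controlled only by the allene axis and remote centres. Attack at the central allene carbon gives a cation whose empty orbital is at first orthogonal to the remaining C6=C7 bond. The acid that starts the cascade is what ionises the C8–O1 bond of A7.
- Comparison: this road is better in step count and at C8. The chosen plan sets against it neutral radical conditions, a polarity-matched and known reaction type, and a C5 centre that is never at stake.

Key step: step 9

Remark: the target is taken as the all-E (3S,5R,8R,3′S,5′R,8′R) isomer; 12, 29 and the diazophosphonate of step 3 are assumed to be purchasable.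

## Route

Step 1
Reactants: 1 (R)-citramalic acid
Product: 2 (R)-2-(2,2,4-trimethyl-5-oxo-1,3-dioxolan-4-yl)acetic acid
Conditions: 2,2-dimethoxypropane, TsOH·H2O (cat.), rt
Reagents that add atoms: 2,2-dimethoxypropane, COC(C)(C)OC
Why: Acid-catalysed acetonide (dioxolanone) formation should engage only the α-hydroxy acid unit and leave the CH2CO2H arm free; the quaternary stereocentre is not involved.

Step 2
Reactants: 2 (R)-2-(2,2,4-trimethyl-5-oxo-1,3-dioxolan-4-yl)acetic acid
Product: 4 (R)-3-hydroxy-3-methyldihydrofuran-2(3H)-one, via hydroxyethyl dioxolanone 3 (not isolated)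
Conditions: BH3·SMe2, THF, 0 °C to rt; MeOH; then TsOH·H2O (cat.), CH2Cl2, rt
Reagents that add atoms: none
Why: Borane reduces a free carboxylic acid in preference to the lactone-type dioxolanone carbonyl; acid-catalysed translactonisation of 3 then expels acetone and should give the γ-lactone.

Step 3
Reactants: 4 (R)-3-hydroxy-3-methyldihydrofuran-2(3H)-one
Product: 6 (R)-3-methylpent-4-yne-1,3-diol, via lactol 5 (not isolated)
Conditions: i-Bu2AlH, CH2Cl2, −78 °C; then MeOH, K2CO3, dimethyl (1-diazo-2-oxopropyl)phosphonate, −78 °C to rt
Reagents that add atoms: dimethyl (1-diazo-2-oxopropyl)phosphonate (Ohira–Bestmann reagent), COP(=O)(OC)C(=[N+]=[N-])C(C)=O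
Why: Half-reduction to the lactol followed in the same flask by Seyferth–Gilbert homologation (Ohira–Bestmann variant) of its open-chain aldehyde form should give the terminal alkyne (C6≡C7); the α-carbon is quaternary and cannot epimerise.

Step 4
Reactants: 6 (R)-3-methylpent-4-yne-1,3-diol
Product: 7 (R)-3-methyl-1,3-bis(trimethylsilyloxy)pent-4-yne
Conditions: Me3SiCl, imidazole, CH2Cl2, 0 °C to rt
Reagents that add atoms: chlorotrimethylsilane, C[Si](C)(C)Cl
Why: Silylation of both hydroxyls removes the acidic protons, so that one equivalent of base in the next step metalates only the alkyne.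

Step 5
Reactants: 7 (R)-3-methyl-1,3-bis(trimethylsilyloxy)pent-4-yne, 8 ethyl chloroformate
Product: 10 ethyl (R)-4,6-dihydroxy-4-methylhex-2-ynoate, via bis-silyl ynoate 9 (not isolated)
Conditions: n-BuLi, THF, −78 °C; ClCO2Et, −78 to −20 °C; then 1 M HCl, THF, 0 °C
Reagents that add atoms: none
Why: Acylation of the lithium acetylide with the chloroformate forms C7–C8; dilute acid in the work-up should remove both trimethylsilyl ethers without touching the ynoate.

Step 6
Reactants: 10 ethyl (R)-4,6-dihydroxy-4-methylhex-2-ynoate
Product: 11 ethyl (R)-4-hydroxy-4-methyl-6-oxohex-2-ynoate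
Conditions: TEMPO (cat.), PhI(OAc)2, CH2Cl2, rt
Reagents that add atoms: none
Why: The oxoammonium oxidation is selective for the primary alcohol, the tertiary propargylic alcohol cannot be oxidised, and the non-basic medium avoids addition of the hydroxyl to the ynoate.

Step 7
Reactants: 11 ethyl (R)-4-hydroxy-4-methyl-6-oxohex-2-ynoate, 12 2-methylallylboronic acid pinacol ester
Product: 13 ethyl (4R)-4,6-dihydroxy-4,8-dimethylnon-8-en-2-ynoate (both C6 epimers)
Conditions: CH2Cl2, rt; aq. NaHCO3
Reagents that add atoms: none
Why: Allylboration through a six-membered chair transition state is selective for the aldehyde over the ynoate ester; the new carbinol (C3 of the target) is formed as a mixture, which does not matter because it is oxidised in the next step.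

Step 8
Reactants: 13 ethyl (4R)-4,6-dihydroxy-4,8-dimethylnon-8-en-2-ynoate
Product: 14 ethyl (R)-4-hydroxy-4,8-dimethyl-6-oxonon-8-en-2-ynoate
Conditions: Dess–Martin periodinane, NaHCO3, CH2Cl2, 0 °C to rt
Reagents that add atoms: none
Why: Buffered Dess–Martin oxidation converts the secondary alcohol to the ketone under neutral conditions, which should keep the β,γ-unsaturated ketone out of conjugation and the β-hydroxy ketone intact; the tertiary alcohol is inert.

Step 9
Reactants: 14 ethyl (R)-4-hydroxy-4,8-dimethyl-6-oxonon-8-en-2-ynoate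
Product: 17 (7aR)-4,4,7a-trimethyl-5,7a-dihydro-1-benzofuran-2,6(4H,7H)-dione, via Z-enoate 15 (not isolated), via E-enoate 16 (not isolated)
Conditions: Fe(acac)3 (0.3 equiv), PhSiH3, EtOH/(CH2OH)2, 60 °C; then PhSH (cat.), AIBN (cat.), PPTS (cat.), 78 °C
Reagents that add atoms: none
Why: An iron hydride formed from Fe(acac)3 and PhSiH3 transfers a hydrogen atom to the CH2 terminus of the isopropenyl group, giving the tertiary C1 radical and with it the gem-dimethyl group. This nucleophilic radical adds 6-exo-dig to C6, the β-carbon of the ynoate, forming C1–C6 and ring A; the α-ester vinyl radical at C7 is then reduced (divalent iron and ethanol, or hydrogen-atom transfer) to the enoates 15 and 16. In 15 the ester is cis to C5 and the tertiary hydroxyl closes the butenolide by 5-exo-trig acyl substitution at C8, releasing ethanol. 16 cannot lactonise; thiyl radicals add reversibly at C7 and equilibrate 16 with 15, whose lactonisation drains the mixture toward 17. The closest known reaction type is the iron-hydride hydrogen-atom-transfer radical conjugate (Giese) cyclisation onto electron-poor π bonds, here combined with the known lactonisation of γ-hydroxy Z-enoates. No stereocentre is formed; C5 comes from 1 and is never a radical or ionic site. The selectivity needed is hydrogen-atom transfer to the electron-rich 1,1-disubstituted alkene rather than the electron-poor alkyne, and 6-exo rather than 7-endo closure; the second is secured by polarity matching (β-attack) and by the quaternary C5 in the tether. The linear sp acceptor is what allows two fully substituted carbons to be joined.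

Step 10
Reactants: 17 (7aR)-4,4,7a-trimethyl-5,7a-dihydro-1-benzofuran-2,6(4H,7H)-dione
Product: 18 (6S,7aR)-6-hydroxy-4,4,7a-trimethyl-5,6,7,7a-tetrahydro-1-benzofuran-2(4H)-one (loliolide)
Conditions: LiBH(s-Bu)3, THF, −78 °C; sat. NH4Cl
Reagents that add atoms: none
Why: The hindered trialkylborohydride should attack the C3 ketone from the equatorial side, because the axial side is blocked by the syn-axial methyl groups at C1 and C5; this gives the axial 3S alcohol, cis to the C5 methyl. Conjugate reduction of the β,β-disubstituted butenolide should be slow at −78 °C.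

Step 11
Reactants: 18 (6S,7aR)-6-hydroxy-4,4,7a-trimethyl-5,6,7,7a-tetrahydro-1-benzofuran-2(4H)-one
Product: 20 (6S,7aR)-4,4,7a-trimethyl-2,4,5,6,7,7a-hexahydro-1-benzofuran-2,6-diyl diacetate (both C2 anomers), via lactol 19 (not isolated)
Conditions: i-Bu2AlH, CH2Cl2, −78 °C; then pyridine, DMAP, Ac2O, −78 °C to rt
Reagents that add atoms: acetic anhydride, CC(=O)OC(C)=O
Why: Reductive acetylation (Rychnovsky): the aluminium hemiacetal from 1,2-reduction of the lactone is trapped in the flask as the α-acetoxy ether, and the C3 aluminium alkoxide is acetylated as well, which protects C3. C5 is quaternary, so the lactol cannot aromatise to a furan.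

Step 12
Reactants: 21 but-2-yn-1-ol
Product: 22 (but-2-yn-1-yloxy)(tert-butyl)dimethylsilane
Conditions: t-BuMe2SiCl, imidazole, CH2Cl2, rt
Reagents that add atoms: tert-butyldimethylsilyl chloride, CC(C)(C)[Si](C)(C)Cl
Why: Standard silylation of a primary alcohol; the ether also provides the electronic bias for the next step.

Step 13
Reactants: 22 (but-2-yn-1-yloxy)(tert-butyl)dimethylsilane
Product: 23 (Z)-tert-butyldimethyl{[3-(4,4,5,5-tetramethyl-1,3,2-dioxaborolan-2-yl)but-2-en-1-yl]oxy}silane
Conditions: B2pin2, CuCl (cat.), PCy3 (cat.), NaOt-Bu (cat.), MeOH, THF, rt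
Reagents that add atoms: bis(pinacolato)diboron, CC1(C)OB(OC1(C)C)B1OC(C)(C)C(C)(C)O1
Why: Copper-catalysed protoboration (syn borylcupration, then protonation by methanol) of a propargylic ether should place boron on the carbon remote from oxygen, with boron and hydrogen cis; boron is therefore trans to the CH2O group.

Step 14
Reactants: 23 (Z)-tert-butyldimethyl{[3-(4,4,5,5-tetramethyl-1,3,2-dioxaborolan-2-yl)but-2-en-1-yl]oxy}silane
Product: 24 potassium (Z)-{4-[(tert-butyldimethylsilyl)oxy]but-2-en-2-yl}trifluoroborate
Conditions: KHF2, MeOH/H2O, rt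
Reagents that add atoms: potassium hydrogen difluoride, [K+].[F-].F
Why: Standard conversion of a pinacol boronate into the trifluoroborate, with retention of alkene geometry; the alkyl silyl ether should survive at room temperature.

Step 15
Reactants: 20 (6S,7aR)-4,4,7a-trimethyl-2,4,5,6,7,7a-hexahydro-1-benzofuran-2,6-diyl diacetate, 24 potassium (Z)-{4-[(tert-butyldimethylsilyl)oxy]but-2-en-2-yl}trifluoroborate
Product: 25 (2R,6S,7aR)-2-[(2E)-4-{[tert-butyl(dimethyl)silyl]oxy}but-2-en-2-yl]-4,4,7a-trimethyl-2,4,5,6,7,7a-hexahydro-1-benzofuran-6-yl acetate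
Conditions: BF3·OEt2, MeCN/CH2Cl2, −40 to 0 °C
Reagents that add atoms: none
Why: BF3 ionises the allylic acetal acetate to the conjugated oxocarbenium ion, and the alkenyl group is transferred from boron by ipso attack with retention of geometry (addition of an organotrifluoroborate to an oxocarbenium ion); attack goes to C8 because C6 is fully substituted. C8 is set by approach anti to the C5 methyl, the face that carries only ring methylene hydrogens; the preference is expected to be modest, so the 8S epimer is removed by chromatography here or after step 16.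

Step 16
Reactants: 25 (2R,6S,7aR)-2-[(2E)-4-{[tert-butyl(dimethyl)silyl]oxy}but-2-en-2-yl]-4,4,7a-trimethyl-2,4,5,6,7,7a-hexahydro-1-benzofuran-6-yl acetate
Product: 26 (2R,6S,7aR)-2-[(2E)-4-hydroxybut-2-en-2-yl]-4,4,7a-trimethyl-2,4,5,6,7,7a-hexahydro-1-benzofuran-6-yl acetate
Conditions: Bu4NF, AcOH, THF, 0 °C to rt
Reagents that add atoms: none
Why: Buffered fluoride cleaves the primary allylic silyl ether under nearly neutral conditions, which should leave the acetate and the acid-sensitive C8–O1 bond untouched.

Step 17
Reactants: 26 (2R,6S,7aR)-2-[(2E)-4-hydroxybut-2-en-2-yl]-4,4,7a-trimethyl-2,4,5,6,7,7a-hexahydro-1-benzofuran-6-yl acetate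
Product: 28 {(2E)-3-[(2R,6S,7aR)-6-acetoxy-4,4,7a-trimethyl-2,4,5,6,7,7a-hexahydro-1-benzofuran-2-yl]but-2-en-1-yl}triphenylphosphonium bromide, via allylic bromide 27 (not isolated)
Conditions: CBr4, PPh3, 2,6-lutidine, CH2Cl2, −20 °C; then PPh3, rt
Reagents that add atoms: triphenylphosphine, c1ccc(cc1)P(c1ccccc1)c1ccccc1; carbon tetrabromide, BrC(Br)(Br)Br
Why: Appel bromination of the primary allylic alcohol, followed in the same flask by SN2 quaternisation of the labile bromide with a second portion of PPh3; this neutral sequence avoids the acidic phosphine hydrobromide method, which would ionise C8–O1.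

Step 18
Reactants: 28 {(2E)-3-[(2R,6S,7aR)-6-acetoxy-4,4,7a-trimethyl-2,4,5,6,7,7a-hexahydro-1-benzofuran-2-yl]but-2-en-1-yl}triphenylphosphonium bromide (2 equiv), 29 (2E,4E,6E)-2,7-dimethylocta-2,4,6-trienedial
Product: 31 (3S,5R,8R,3′S,5′R,8′R)-auroxanthin, via auroxanthin diacetate 30 (not isolated)
Conditions: NaOMe added slowly to 28 and 29, MeOH/CH2Cl2, 0 °C to rt, then excess NaOMe, rt; then EtOH, reflux, argon, dark
Reagents that add atoms: none
Why: A double Wittig reaction of the semi-stabilised allylic ylide, generated in the presence of the dialdehyde, forms both C11=C12 bonds; any 11Z isomers are sterically hindered and should equilibrate thermally to the all-E chain. The excess methoxide then removes both acetates by transesterification (Zemplén); C3, C5 and C8 are not touched.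

## Compound list

1 | (R)-citramalic acid [(2R)-2-hydroxy-2-methylbutanedioic acid] | C[C@@](O)(CC(=O)O)C(=O)O | starting material
2 | (R)-2-(2,2,4-trimethyl-5-oxo-1,3-dioxolan-4-yl)acetic acid | C[C@]1(CC(=O)O)OC(C)(C)OC1=O | intermediate
3 | (R)-5-(2-hydroxyethyl)-2,2,5-trimethyl-1,3-dioxolan-4-one | C[C@]1(CCO)OC(C)(C)OC1=O | intermediate (not isolated)
4 | (R)-3-hydroxy-3-methyldihydrofuran-2(3H)-one | C[C@@]1(O)CCOC1=O | intermediate
5 | (3R)-3-methyltetrahydrofuran-2,3-diol (lactol, both anomers) | C[C@@]1(O)CCOC1O | intermediate (not isolated)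
6 | (R)-3-methylpent-4-yne-1,3-diol | C#C[C@](C)(O)CCO | intermediate
7 | (R)-3-methyl-1,3-bis(trimethylsilyloxy)pent-4-yne | C#C[C@](C)(O[Si](C)(C)C)CCO[Si](C)(C)C | intermediate
8 | ethyl chloroformate | CCOC(=O)Cl | starting material
9 | ethyl (R)-4-methyl-4,6-bis(trimethylsilyloxy)hex-2-ynoate | CCOC(=O)C#C[C@](C)(O[Si](C)(C)C)CCO[Si](C)(C)C | intermediate (not isolated)
10 | ethyl (R)-4,6-dihydroxy-4-methylhex-2-ynoate | CCOC(=O)C#C[C@](C)(O)CCO | intermediate
11 | ethyl (R)-4-hydroxy-4-methyl-6-oxohex-2-ynoate | CCOC(=O)C#C[C@](C)(O)CC=O | intermediate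
12 | 2-methylallylboronic acid pinacol ester | CC(=C)CB1OC(C)(C)C(C)(C)O1 | starting material
13 | ethyl (4R)-4,6-dihydroxy-4,8-dimethylnon-8-en-2-ynoate (both C6 epimers) | CCOC(=O)C#C[C@](C)(O)CC(O)CC(C)=C | intermediate
14 | ethyl (R)-4-hydroxy-4,8-dimethyl-6-oxonon-8-en-2-ynoate | CCOC(=O)C#C[C@](C)(O)CC(=O)CC(C)=C | intermediate
15 | ethyl (2Z)-2-[(2R)-2-hydroxy-2,6,6-trimethyl-4-oxocyclohexylidene]acetate | CCOC(=O)/C=C1/C(C)(C)CC(=O)C[C@@]1(C)O | intermediate (not isolated)
16 | ethyl (2E)-2-[(2R)-2-hydroxy-2,6,6-trimethyl-4-oxocyclohexylidene]acetate | CCOC(=O)/C=C1\C(C)(C)CC(=O)C[C@@]1(C)O | intermediate (not isolated)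
17 | (7aR)-4,4,7a-trimethyl-5,7a-dihydro-1-benzofuran-2,6(4H,7H)-dione | O=C1C=C2C(C)(C)CC(=O)C[C@@]2(C)O1 | intermediate
18 | (6S,7aR)-6-hydroxy-4,4,7a-trimethyl-5,6,7,7a-tetrahydro-1-benzofuran-2(4H)-one (loliolide) | O=C1C=C2C(C)(C)C[C@H](O)C[C@@]2(C)O1 | intermediate
19 | (6S,7aR)-4,4,7a-trimethyl-2,4,5,6,7,7a-hexahydro-1-benzofuran-2,6-diol (both C2 anomers) | OC1C=C2C(C)(C)C[C@H](O)C[C@@]2(C)O1 | intermediate (not isolated)
20 | (6S,7aR)-4,4,7a-trimethyl-2,4,5,6,7,7a-hexahydro-1-benzofuran-2,6-diyl diacetate (both C2 anomers) | CC(=O)OC1C=C2C(C)(C)C[C@H](OC(C)=O)C[C@@]2(C)O1 | intermediate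
21 | but-2-yn-1-ol | CC#CCO | starting material
22 | (but-2-yn-1-yloxy)(tert-butyl)dimethylsilane | CC#CCO[Si](C)(C)C(C)(C)C | intermediate
23 | (Z)-tert-butyldimethyl{[3-(4,4,5,5-tetramethyl-1,3,2-dioxaborolan-2-yl)but-2-en-1-yl]oxy}silane | C/C(B1OC(C)(C)C(C)(C)O1)=C\CO[Si](C)(C)C(C)(C)C | intermediate
24 | potassium (Z)-{4-[(tert-butyldimethylsilyl)oxy]but-2-en-2-yl}trifluoroborate | [K+].C/C(=C\CO[Si](C)(C)C(C)(C)C)[B-](F)(F)F | intermediate
25 | (2R,6S,7aR)-2-[(2E)-4-{[tert-butyl(dimethyl)silyl]oxy}but-2-en-2-yl]-4,4,7a-trimethyl-2,4,5,6,7,7a-hexahydro-1-benzofuran-6-yl acetate | CC(C)(C)[Si](C)(C)OC/C=C(\C)[C@H]1C=C2C(C)(C)C[C@H](OC(C)=O)C[C@@]2(C)O1 | intermediate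
26 | (2R,6S,7aR)-2-[(2E)-4-hydroxybut-2-en-2-yl]-4,4,7a-trimethyl-2,4,5,6,7,7a-hexahydro-1-benzofuran-6-yl acetate | OC/C=C(\C)[C@H]1C=C2C(C)(C)C[C@H](OC(C)=O)C[C@@]2(C)O1 | intermediate
27 | (2R,6S,7aR)-2-[(2E)-4-bromobut-2-en-2-yl]-4,4,7a-trimethyl-2,4,5,6,7,7a-hexahydro-1-benzofuran-6-yl acetate | BrC/C=C(\C)[C@H]1C=C2C(C)(C)C[C@H](OC(C)=O)C[C@@]2(C)O1 | intermediate (not isolated)
28 | {(2E)-3-[(2R,6S,7aR)-6-acetoxy-4,4,7a-trimethyl-2,4,5,6,7,7a-hexahydro-1-benzofuran-2-yl]but-2-en-1-yl}triphenylphosphonium bromide | [Br-].c1ccccc1[P+](c1ccccc1)(c1ccccc1)C/C=C(\C)[C@H]1C=C2C(C)(C)C[C@H](OC(C)=O)C[C@@]2(C)O1 | intermediate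
29 | (2E,4E,6E)-2,7-dimethylocta-2,4,6-trienedial | O=C/C(C)=C/C=C/C=C(\C)C=O | starting material
30 | (8R,8′R)-auroxanthin 3,3′-diacetate | CC(/C=C/C=C(\C)[C@H]1C=C2C(C)(C)C[C@H](OC(C)=O)C[C@@]2(C)O1)=C\C=C\C=C(C)\C=C\C=C(/C)[C@H]1C=C2C(C)(C)C[C@H](OC(C)=O)C[C@@]2(C)O1 | intermediate (not isolated)
31 | (3S,5R,8R,3′S,5′R,8′R)-auroxanthin | CC(/C=C/C=C(\C)[C@H]1C=C2C(C)(C)C[C@H](O)C[C@@]2(C)O1)=C\C=C\C=C(C)\C=C\C=C(/C)[C@H]1C=C2C(C)(C)C[C@H](O)C[C@@]2(C)O1 | target

## Step count and least certain steps

Total: 18 steps. Longest linear sequence: 15 steps (steps 1–11 and 15–18, from 1 to 31); steps 12–14 make the side arm.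

**Step 9 (key step).** The most likely failure is incomplete funnelling of the E-enoate: thiyl radicals must add at C7 next to a carbon flanked by two quaternary centres, and the prolonged heating this needs may cost material through β-elimination or retro-aldol cleavage of the β-hydroxy ketone. Simple reduction of the C1 radical before 6-exo-dig closure is the second risk.
Fallback (sets out from 13, returns at 17): the lactone is closed before the radical step, so the acceptor geometry is fixed and the acceptor is the ordinary alkene case.
- Semihydrogenation of 13 (H2, Pd on CaCO3 poisoned with Pb(OAc)2, quinoline) gives the Z-enoate, which lactonises to the side-chain butenolide (5R)-5-(2-hydroxy-4-methylpent-4-en-1-yl)-5-methylfuran-2(5H)-one F1.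
- The same iron hydride conditions close ring A 6-exo-trig onto the butenolide β-carbon, giving the cis-fused lactone (3aS,7aR)-6-hydroxy-4,4,7a-trimethylhexahydro-1-benzofuran-2(3H)-one F2.
- Selenenylation of the lactone enolate (LiN(i-Pr)2, PhSeBr) gives the 3-(phenylselanyl) derivative of that lactone F3.
- Oxidation with H2O2 and syn-elimination restore C6=C7 in (7aR)-6-hydroxy-4,4,7a-trimethyl-5,6,7,7a-tetrahydro-1-benzofuran-2(4H)-one F4 (both C6 epimers), and Dess–Martin oxidation gives 17.

**Step 15.** Poor facial selectivity at the flat oxocarbenium ion is the main risk, since the two faces differ only by methyl against ring methylene at C5 and C1. Re-ionisation of the product by the Lewis acid is a second.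
Fallback (sets out from 20, returns at 25): kinetic control at C8 is given up and the lability of the C8–O1 bond is used instead. The coupling is run for conversion only, and 25 is separated from its C8 epimer, (2S,6S,7aR)-2-[(2E)-4-{[tert-butyl(dimethyl)silyl]oxy}but-2-en-2-yl]-4,4,7a-trimethyl-2,4,5,6,7,7a-hexahydro-1-benzofuran-6-yl acetate F5. F5 is re-equilibrated with 25 by a trace of camphorsulfonic acid in CH2Cl2 (reversible ionisation of the doubly allylic C8–O1 bond and reclosure by the C5 oxygen, as known for furanoid carotenoid end groups), and the mixture is separated again.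

**Step 18.** The ylide is conjugated to the C8–O1 bond, so reversible ring opening by vinylogous β-elimination could epimerise C8 under base. Incomplete Z-to-E equilibration and single instead of double olefination are further risks.
Fallback (sets out from 26, returns at 30): a Julia–Kocienski olefination, in which the carbanion exists only at −78 °C in the presence of the aldehyde.
- Mitsunobu reaction of 26 with 1-phenyl-1H-tetrazole-5-thiol (PPh3, diisopropyl azodicarboxylate) gives the sulfide 5-{[(2E)-3-[(2R,6S,7aR)-6-acetoxy-4,4,7a-trimethyl-2,4,5,6,7,7a-hexahydro-1-benzofuran-2-yl]but-2-en-1-yl]sulfanyl}-1-phenyl-1H-tetrazole F6.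
- Oxidation with H2O2 and (NH4)6Mo7O24 (cat.) gives the corresponding sulfone F7.
- KN(SiMe3)2 is added at −78 °C to F7 and 29 to give 30, which is deacetylated (K2CO3, MeOH) to 31.

**Step 3.** The transient α-hydroxy aldehyde may undergo base-induced α-ketol rearrangement before it is homologated, and the small water-soluble diol may be lost on isolation.
Fallback (sets out from 4, returns at 6): the tertiary hydroxyl is protected before the aldehyde is unmasked.
- Silylation (Et3SiOTf, 2,6-lutidine) gives (R)-3-methyl-3-[(triethylsilyl)oxy]dihydrofuran-2(3H)-one F8.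
- Reduction with i-Bu2AlH gives the lactol (3R)-3-methyl-3-[(triethylsilyl)oxy]tetrahydrofuran-2-ol F9.
- Diazophosphonate homologation gives (R)-3-methyl-3-[(triethylsilyl)oxy]pent-4-yn-1-ol F10, and Bu4NF returns 6.

## Further compounds

F1 | step 9 | (5R)-5-(2-hydroxy-4-methylpent-4-en-1-yl)-5-methylfuran-2(5H)-one (both carbinol epimers) | C=C(C)CC(O)C[C@@]1(C)OC(=O)C=C1
F2 | step 9 | (3aS,7aR)-6-hydroxy-4,4,7a-trimethylhexahydro-1-benzofuran-2(3H)-one (both C6 epimers) | O=C1C[C@H]2C(C)(C)CC(O)C[C@@]2(C)O1
F3 | step 9 | cis-fused (7aR)-6-hydroxy-4,4,7a-trimethyl-3-(phenylselanyl)hexahydro-1-benzofuran-2(3H)-one | O=C1C([Se]c3ccccc3)[C@H]2C(C)(C)CC(O)C[C@@]2(C)O1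
F4 | step 9 | (7aR)-6-hydroxy-4,4,7a-trimethyl-5,6,7,7a-tetrahydro-1-benzofuran-2(4H)-one (both C6 epimers) | O=C1C=C2C(C)(C)CC(O)C[C@@]2(C)O1
F5 | step 15 | (2S,6S,7aR)-2-[(2E)-4-{[tert-butyl(dimethyl)silyl]oxy}but-2-en-2-yl]-4,4,7a-trimethyl-2,4,5,6,7,7a-hexahydro-1-benzofuran-6-yl acetate | CC(C)(C)[Si](C)(C)OC/C=C(\C)[C@@H]1C=C2C(C)(C)C[C@H](OC(C)=O)C[C@@]2(C)O1
F6 | step 18 | 5-{[(2E)-3-[(2R,6S,7aR)-6-acetoxy-4,4,7a-trimethyl-2,4,5,6,7,7a-hexahydro-1-benzofuran-2-yl]but-2-en-1-yl]sulfanyl}-1-phenyl-1H-tetrazole | c1ccc(cc1)-n1nnnc1SC/C=C(\C)[C@H]1C=C2C(C)(C)C[C@H](OC(C)=O)C[C@@]2(C)O1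
F7 | step 18 | 5-{[(2E)-3-[(2R,6S,7aR)-6-acetoxy-4,4,7a-trimethyl-2,4,5,6,7,7a-hexahydro-1-benzofuran-2-yl]but-2-en-1-yl]sulfonyl}-1-phenyl-1H-tetrazole | c1ccc(cc1)-n1nnnc1S(=O)(=O)C/C=C(\C)[C@H]1C=C2C(C)(C)C[C@H](OC(C)=O)C[C@@]2(C)O1
F8 | step 3 | (R)-3-methyl-3-[(triethylsilyl)oxy]dihydrofuran-2(3H)-one | CC[Si](CC)(CC)O[C@]1(C)CCOC1=O
F9 | step 3 | (3R)-3-methyl-3-[(triethylsilyl)oxy]tetrahydrofuran-2-ol (both anomers) | CC[Si](CC)(CC)O[C@]1(C)CCOC1O
F10 | step 3 | (R)-3-methyl-3-[(triethylsilyl)oxy]pent-4-yn-1-ol | C#C[C@](C)(O[Si](CC)(CC)CC)CCO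
A1 | alternative 1 | ethyl (2E,4R)-5-[(4R)-4-{[tert-butyl(dimethyl)silyl]oxy}-2,6,6-trimethylcyclohex-1-en-1-yl]-4-hydroxy-3-methylpent-2-enoate | CCOC(=O)/C=C(\C)[C@H](O)CC1=C(C)C[C@@H](O[Si](C)(C)C(C)(C)C)CC1(C)C
A2 | alternative 1 | bicyclic C6 phenylselenide of the C15 furanoid ethyl ester, C3 silyl ether | CCOC(=O)/C=C(\C)[C@H]1C[C@@]2([Se]c3ccccc3)C(C)(C)C[C@H](O[Si](C)(C)C(C)(C)C)C[C@@]2(C)O1
A3 | alternative 2 | (2R,6S,7aR)-2-[(2E,4E,6E)-7-iodo-6-methylhepta-2,4,6-trien-2-yl]-4,4,7a-trimethyl-2,4,5,6,7,7a-hexahydro-1-benzofuran-6-ol (C19 alkenyl iodide) | I/C=C(C)/C=C/C=C(\C)[C@H]1C=C2C(C)(C)C[C@H](O)C[C@@]2(C)O1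
A4 | alternative 2 | acetylene | C#C
A5 | alternative 2 | 15,15′-didehydro-(8R,8′R)-auroxanthin | CC(/C=C/C=C(\C)[C@H]1C=C2C(C)(C)C[C@H](O)C[C@@]2(C)O1)=C\C#C\C=C(C)\C=C\C=C(/C)[C@H]1C=C2C(C)(C)C[C@H](O)C[C@@]2(C)O1
A6 | alternative 3 | ethyl (2E,4R)-9-{[tert-butyl(dimethyl)silyl]oxy}-4-hydroxy-3,7,11-trimethyldodeca-2,5,6,11-tetraenoate (C9 configured as C3 of the target, allene axis unspecified) | CCOC(=O)/C=C(\C)[C@H](O)C=C=C(C)C[C@@H](O[Si](C)(C)C(C)(C)C)CC(C)=C
A7 | alternative 3 | C15 furanoid ethyl ester, C3 silyl ether | CCOC(=O)/C=C(\C)[C@H]1C=C2C(C)(C)C[C@H](O[Si](C)(C)C(C)(C)C)C[C@@]2(C)O1
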